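**Retrosynthetic overview**
1. GA55 is gibberellic acid (GA3) plus water across C1=C2, with the new hydroxyl on C1β, cis to the 3β-hydroxyl; every other stereocentre is bought with GA3.
2. C1–O(β) comes from C1–Si(β) by Tamao oxidation with retention.
3. C1–Si is the key bond: a photochemical 5-endo silyl-radical cyclisation from an Si–H group tethered on O3 places silicon on C1β and hydrogen on C2.
4. The tether comes from selective 3-O-silylation of GA3 with chloro(diphenyl)silane.
5. Ring order: rings A–D and the lactone come with GA3; the only ring made is a temporary 1-oxa-2-silolane (O3–Si–C1), closed in step 2 and opened in step 3.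

Assumption: gibberellin numbering and α/β descriptors are used; the C1 hydroxyl in the target SMILES is read as β (cis to the 3β-OH, trans to the 19,10-lactone bridge). The route has not been run; step 2 is a proposal.

**Step 1**
Reactants: 1 gibberellic acid (GA3); 2 chloro(diphenyl)silane
Product: 4 gibberellic acid 3-O-diphenylsilyl ether (free 7-acid), via bis(diphenylsilyl) ether-ester 3 (not isolated)
Conditions: Ph2SiHCl (2.1 equiv), imidazole (4.5 equiv), THF, −40 → 0 °C; then aq. NaH2PO4/Na2HPO4 (pH 7), 0 °C; used at once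
Reagents that add atoms: chloro(diphenyl)silane, Cl[SiH](c1ccccc1)c1ccccc1
Why: Silyl ether formation by substitution at Si–Cl: the carboxylic acid and the secondary allylic 3β-OH are silylated at low temperature while the tertiary bridgehead 13-OH is left, the acyloxysilane alone is hydrolysed in the neutral work-up, and no stereocentre is touched.

**Step 2**
Reactants: 4 gibberellic acid 3-O-diphenylsilyl ether
Product: 5 1β-C,3β-O-(diphenylsilanediyl)-bridged 1,2-dihydro-GA3 (bridged 2,2-diphenyl-1-oxa-2-silolane)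
Conditions: iPr3SiSH (20 mol %), 2,2-dimethoxy-2-phenylacetophenone (10 mol %), 365 nm LEDs, degassed 1,4-dioxane (0.005 M), 25 °C
Reagents that add atoms: none
Why: Proposed new method: photoinitiated, thiol-catalysed radical-chain intramolecular hydrosilylation, in which the thiyl radical made by photolysis of the initiator abstracts the hydridic Si–H (polarity-reversal catalysis), the alkoxydiphenylsilyl radical held over the β face by the pseudoaxial 3β-oxygen adds 5-endo-trig to C1 (allowed by the long Si–O and Si–C bonds, whereas 4-exo closure at C2 would give an oxasiletane), and the secondary C2 radical takes hydrogen from the thiol, so the one-atom tether fixes C1–Si as β and C2 becomes a methylene, with high dilution keeping the silyl radical off the 16-ene of a second molecule; the closest known reaction types are the thermally initiated thiol-catalysed 5-endo cyclisation of acyclic allyloxy(diaryl)silanes and photochemical thiol-co-catalysed intermolecular alkene hydrosilylation, and an endocyclic cis-disubstituted alkene giving a bridged oxasilolane in a substrate with a free acid, a tertiary allylic alcohol and a second alkene is, to my knowledge, not among them.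

**Step 3**
Reactants: 5 1β-C,3β-O-(diphenylsilanediyl)-bridged 1,2-dihydro-GA3
Product: 7 GA55 (1β-hydroxy-1,2-dihydrogibberellic acid), via GA55 1,3-O-diphenylsilylene acetal 6 (not isolated)
Conditions: 30% aq. H2O2 (15 equiv), KF, KHCO3, THF/MeOH 1:1, 25 → 40 °C
Reagents that add atoms: hydrogen peroxide, OO
Why: Tamao oxidation: hydroperoxide adds to the fluoride-activated, strained alkoxysilane and C1 migrates from silicon to oxygen with retention, giving the 1β-oxygen, after which the silylene acetal is hydrolysed in the same medium, and the bicarbonate-buffered conditions leave the lactone, the 16-ene and the C3 configuration alone.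

**Compound list**
1 | gibberellic acid (GA3): 3β,13-dihydroxy-1,16-diene, 7-carboxylic acid, 19,10-lactone | C=C1C[C@]23C[C@@]1(O)CC[C@H]2[C@@]12OC(=O)[C@@](C)([C@H]1[C@@H]3C(=O)O)[C@@H](O)C=C2 | starting material
2 | chloro(diphenyl)silane | Cl[SiH](c1ccccc1)c1ccccc1 | starting material
3 | GA3 3β-O-diphenylsilyl ether, diphenylsilyl 7-ester (13-OH free) | C=C1C[C@]23C[C@@]1(O)CC[C@H]2[C@@]12OC(=O)[C@@](C)([C@H]1[C@@H]3C(=O)O[SiH](c4ccccc4)c4ccccc4)[C@@H](O[SiH](c4ccccc4)c4ccccc4)C=C2 | intermediate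
4 | GA3 3β-O-diphenylsilyl ether (Si–H on O3; 7-CO2H, 13-OH and both alkenes free) | C=C1C[C@]23C[C@@]1(O)CC[C@H]2[C@@]12OC(=O)[C@@](C)([C@H]1[C@@H]3C(=O)O)[C@@H](O[SiH](c4ccccc4)c4ccccc4)C=C2 | intermediate
5 | 1,2-dihydro-GA3 with SiPh2 bonded to C1 (β) and O3 (β), a 2,2-diphenyl-1-oxa-2-silolane bridging C1–C2–C3; C2 is CH2 | C=C1C[C@]23C[C@@]1(O)CC[C@H]2[C@@]12OC(=O)[C@@](C)([C@H]1[C@@H]3C(=O)O)[C@@H](O[Si]4(c5ccccc5)c5ccccc5)C[C@H]24 | intermediate
6 | GA55 1β,3β-O-diphenylsilylene acetal (2,2-diphenyl-1,3,2-dioxasilinane over O1 and O3) | C=C1C[C@]23C[C@@]1(O)CC[C@H]2[C@@]12OC(=O)[C@@](C)([C@H]1[C@@H]3C(=O)O)[C@@H](O[Si]4(c5ccccc5)c5ccccc5)C[C@H]2O4 | intermediate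
7 | GA55 (1β,3β,13-trihydroxy-16-ene, 7-carboxylic acid, 19,10-lactone) | C=C1C[C@]23C[C@@]1(O)CC[C@H]2[C@@]12OC(=O)[C@@](C)([C@H]1[C@@H]3C(=O)O)[C@@H](O)C[C@H]2O | target

**Total step count:** 3
**Longest linear sequence:** 3 steps (1 → 4 → 5 → 7)

**Steps most likely to fail**

Step 2 (proposed new step). Risks: the 5-endo closure onto a ring alkene next to quaternary C10 may be slower than intermolecular silyl-radical addition to the more reactive 16-ene, and the thiol may be lost by hydrothiolation of the 16-ene. Fallback, known chemistry, sets out from 1 and comes back at 7. Allylic oxidation of 1 with MnO2 (acetone, 25 °C) gives 3-oxogibberellic acid (the 1-en-3-one) F8. Weitz–Scheffer epoxidation (30% H2O2, NaHCO3, THF/H2O, 0 °C), with the nucleophile expected on the β face of C1, anti to the C10–O bond, gives the 1β,2β-epoxy-3-ketone F9. Reductive cleavage of the C2–O bond of the epoxy ketone (SmI2, THF/MeOH, −78 °C) gives the 1β-hydroxy-3-ketone F10. K[(s-Bu)3BH] (THF, −78 °C) attacks the ketone from the equatorial α side and gives the axial 3β-alcohol 7.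

Step 1. Risks: partial silylation of the 13-OH (a 13-O–SiH group would cyclise onto C17 in step 2 and destroy the 16-ene), and loss of the labile Si–H ether on work-up. Fallback with a protecting group for O13, sets out from 1 and comes back at 7. Exhaustive acetylation (Ac2O, pyridine, 4-(dimethylamino)pyridine, 25 °C) gives 3,13-di-O-acetylgibberellic acid F1. The secondary allylic acetate alone is removed (K2CO3, aq. MeOH, 0 °C) to give 13-O-acetylgibberellic acid F2. Silylation as in step 1 passes through the 13-O-acetyl bis(diphenylsilyl) ether-ester F3 to 13-O-acetylgibberellic acid 3-O-diphenylsilyl ether F4. Cyclisation as in step 2 gives the 13-O-acetyl bridged oxasilolane F5. Oxidation as in step 3 passes through the 13-O-acetyl-GA55 silylene acetal F6 to 13-O-acetyl-GA55 F7. Deacetylation (K2CO3, aq. MeOH, 25 °C, pH kept near 10 to avoid retro-aldol epimerisation at C3) gives 7.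

Step 3. Risks: slow oxidation of the hindered secondary C1–Si bond, competing phenyl migration that uses up peroxide, and base-induced epimerisation at C3 if heating is needed. Fallback with boron in place of silicon as the oxygen precursor, sets out from 1 and comes back at 7. The enone F8, made as in the fallback to step 2, is β-borylated (B2pin2, CuSO4 5 mol %, 4-picoline, H2O/THF, 25 °C) to the 1β-(pinacolboryl)-3-ketone F11, assuming the same β-face preference at C1. Oxidation of the C–B bond with retention (NaBO3·4H2O, THF/H2O, 25 °C) gives the hydroxy ketone F10, which is reduced with K[(s-Bu)3BH] as above to 7.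

**Further compounds**
F1 | step 1 | 3,13-di-O-acetylgibberellic acid | C=C1C[C@]23C[C@@]1(OC(C)=O)CC[C@H]2[C@@]12OC(=O)[C@@](C)([C@H]1[C@@H]3C(=O)O)[C@@H](OC(C)=O)C=C2
F2 | step 1 | 13-O-acetylgibberellic acid | C=C1C[C@]23C[C@@]1(OC(C)=O)CC[C@H]2[C@@]12OC(=O)[C@@](C)([C@H]1[C@@H]3C(=O)O)[C@@H](O)C=C2
F3 | step 1 | 13-O-acetylgibberellic acid 3-O-diphenylsilyl ether, diphenylsilyl 7-ester | C=C1C[C@]23C[C@@]1(OC(C)=O)CC[C@H]2[C@@]12OC(=O)[C@@](C)([C@H]1[C@@H]3C(=O)O[SiH](c4ccccc4)c4ccccc4)[C@@H](O[SiH](c4ccccc4)c4ccccc4)C=C2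
F4 | step 1 | 13-O-acetylgibberellic acid 3-O-diphenylsilyl ether | C=C1C[C@]23C[C@@]1(OC(C)=O)CC[C@H]2[C@@]12OC(=O)[C@@](C)([C@H]1[C@@H]3C(=O)O)[C@@H](O[SiH](c4ccccc4)c4ccccc4)C=C2
F5 | step 1 | 13-O-acetyl 1β-C,3β-O-(diphenylsilanediyl)-bridged 1,2-dihydro-GA3 | C=C1C[C@]23C[C@@]1(OC(C)=O)CC[C@H]2[C@@]12OC(=O)[C@@](C)([C@H]1[C@@H]3C(=O)O)[C@@H](O[Si]4(c5ccccc5)c5ccccc5)C[C@H]24
F6 | step 1 | 13-O-acetyl-GA55 1β,3β-O-diphenylsilylene acetal | C=C1C[C@]23C[C@@]1(OC(C)=O)CC[C@H]2[C@@]12OC(=O)[C@@](C)([C@H]1[C@@H]3C(=O)O)[C@@H](O[Si]4(c5ccccc5)c5ccccc5)C[C@H]2O4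
F7 | step 1 | 13-O-acetyl-GA55 | C=C1C[C@]23C[C@@]1(OC(C)=O)CC[C@H]2[C@@]12OC(=O)[C@@](C)([C@H]1[C@@H]3C(=O)O)[C@@H](O)C[C@H]2O
F8 | step 2 | 3-oxogibberellic acid (1-en-3-one) | C=C1C[C@]23C[C@@]1(O)CC[C@H]2[C@@]12OC(=O)[C@@](C)([C@H]1[C@@H]3C(=O)O)C(=O)C=C2
F9 | step 2 | 1β,2β-epoxy-3-oxo-1,2-dihydrogibberellic acid | C=C1C[C@]23C[C@@]1(O)CC[C@H]2[C@@]12OC(=O)[C@@](C)([C@H]1[C@@H]3C(=O)O)C(=O)[C@@H]4[C@H]2O4
F10 | step 2 | 1β-hydroxy-3-oxo-1,2-dihydrogibberellic acid (3-dehydro-GA55) | C=C1C[C@]23C[C@@]1(O)CC[C@H]2[C@@]12OC(=O)[C@@](C)([C@H]1[C@@H]3C(=O)O)C(=O)C[C@H]2O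
F11 | step 3 | 1β-(4,4,5,5-tetramethyl-1,3,2-dioxaborolan-2-yl)-3-oxo-1,2-dihydrogibberellic acid | C=C1C[C@]23C[C@@]1(O)CC[C@H]2[C@@]12OC(=O)[C@@](C)([C@H]1[C@@H]3C(=O)O)C(=O)C[C@H]2B4OC(C)(C)C(C)(C)O4
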